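**Plan**
- Retrosynthesis: ring A is opened at C4a–C5 (Claisen) and the C6–C5 acetate unit is removed at C6–C7, leaving a 2-aryl-2,3-dihydropyran-4-one with a CH2CO2Me arm (C8, C7). Ring C is then cut at C2–C3 and O1–C8a, and the prenyl group at the aryl–CH2 bond.
- Enabling feature: O1–C2 with its aryl group is the carbonyl of 4-methoxy-3-prenylbenzaldehyde. C3–C4–C4a–C8a is the terminal 1,3-dioxygenated diene of a persilylated triketide, with oxygen already on C4 and C8a.
- Forward order: Suzuki prenylation gives the aldehyde; silylation of methyl 3,5-dioxohexanoate gives the triene; a catalytic asymmetric oxa-[4+2] annulation closes ring C; ester to acid to β-keto ester adds C6 and C5; a Claisen condensation closes ring A last.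
- C8 and C7 are carried in on the diene and not added by enolising a 6-methyl-dihydropyranone, because such ketones are expected to deprotonate at C3, and the C3 enolate can expel O1 and destroy C2.
- Stereochemistry: the only stereocentre (2S) is set in the C2–C3 bond formation by a Ti(OiPr)4/(S)-BINOL catalyst; no later step uses a base able to enolise C3.

Key step: step 4

Remark: atom labels C2 to C8a and ring letters refer to the flavanone numbering of the target, also in intermediates.
Remark: methyl 3,5-dioxohexanoate is taken as purchasable (it is otherwise one step from dehydroacetic acid and magnesium methoxide).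
Remark: with Ti(OiPr)4/BINOL the (S)-ligand is assumed to expose the Si face of an aromatic aldehyde, by analogy with the allylation and Mukaiyama aldol series; Si-face attack gives 2S. The sense should be confirmed on the first batch, and (R)-BINOL used if it is reversed.

**Step 1**
Reactants: 1 (5-formyl-2-methoxyphenyl)boronic acid; 2 1-bromo-3-methylbut-2-ene (prenyl bromide)
Product: 3 4-methoxy-3-(3-methylbut-2-en-1-yl)benzaldehyde
Conditions: Pd(PPh3)4 (3 mol %), K2CO3 (2 equiv), toluene, 80 °C
Reagents that add atoms: none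
Why: Suzuki–Miyaura allyl–aryl coupling, in which the aryl group should be delivered to the unhindered primary terminus of the π-prenyl palladium intermediate to give the linear prenyl arene, while the aldehyde is safe because no allylboron reagent is present.

**Step 2**
Reactants: 4 methyl 3,5-dioxohexanoate
Product: 5 methyl 3,5-bis(trimethylsilyloxy)hexa-2,4-dienoate (mixture of double-bond isomers)
Conditions: Me3SiCl (2.3 equiv), Et3N (2.5 equiv), ZnCl2 (5 mol %), toluene, rt to 40 °C; filter, concentrate
Reagents that add atoms: chlorotrimethylsilane, C[Si](C)(C)Cl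
Why: silyl enol ether formation under amine conditions should cap both 1,3-dicarbonyl enols of the triketide.

**Step 3**
Reactants: 5 methyl 3,5-bis(trimethylsilyloxy)hexa-2,4-dienoate
Product: 6 1-methoxy-1,3,5-tris(trimethylsilyloxy)hexa-1,3,5-triene (mixture of double-bond isomers, used crude)
Conditions: LiN(iPr)2 (1.15 equiv), THF, −78 °C; Me3SiCl, −78 to 0 °C; pentane extraction
Reagents that add atoms: chlorotrimethylsilane, C[Si](C)(C)Cl
Why: the terminal methyl is the only site of 5 with removable protons, so deprotonation and O-silylation of the extended ester enolate (silyl ketene acetal formation) should give the triene with unambiguous regiochemistry.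

**Step 4**
Reactants: 3 4-methoxy-3-(3-methylbut-2-en-1-yl)benzaldehyde; 6 1-methoxy-1,3,5-tris(trimethylsilyloxy)hexa-1,3,5-triene (1.3 equiv)
Product: 9 methyl 2-[(2S)-2-[4-methoxy-3-(3-methylbut-2-en-1-yl)phenyl]-4-oxo-3,4-dihydro-2H-pyran-6-yl]acetate, via silylated aldol adduct 7 (not isolated), via hydroxy diketo ester 8 (not isolated)
Conditions: Ti(OiPr)4 (10 mol %), (S)-BINOL (10 mol %), 4 Å molecular sieves, THF, −78 to −20 °C; then CF3CO2H (1.5 equiv), CH2Cl2, 0 °C, short contact
Reagents that add atoms: none
Why: The BINOL-bound tetravalent titanium Lewis acid activates the aldehyde, and the terminal CH2 of triene 6 (its least hindered carbon, activated by all three oxygen donors) adds to the carbonyl carbon in a Mukaiyama aldol sense, forming C2–C3 with silyl transfer to the aldolate (7). This is the stepwise aldol–cyclocondensation form of the catalytic asymmetric hetero-Diels–Alder reaction of 1,3-dioxygenated silyloxy dienes with aromatic aldehydes, the closest precedent being the Ti(OiPr)4/BINOL aldol of the bis(silyloxy) diene of methyl acetoacetate. Acid then removes the silyl groups (8), and the C2 hydroxyl closes ring C by 6-exo-trig addition to the C8a carbonyl and loss of water, forming O1–C8a with the enol ether conjugated to the C4 ketone. The only stereocentre, C2, is fixed in the C–C bond formation by the chiral ligand, which is expected to expose the Si face of the aldehyde and so give 2S; ring closure does not touch the C2–O bond. The step needs face selectivity at the aldehyde (ligand), attack through the triene terminus and not through its internal carbons (low temperature, slight excess of 6), and cyclodehydration in preference to lactonisation of the 3,5-dioxo ester or ionisation of the 4-alkoxybenzylic carbinol (little acid, 0 °C). The CH2CO2Me arm is a spectator that becomes C8 and C7.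

**Step 5**
Reactants: 9 methyl 2-[(2S)-2-[4-methoxy-3-(3-methylbut-2-en-1-yl)phenyl]-4-oxo-3,4-dihydro-2H-pyran-6-yl]acetate
Product: 10 2-[(2S)-2-[4-methoxy-3-(3-methylbut-2-en-1-yl)phenyl]-4-oxo-3,4-dihydro-2H-pyran-6-yl]acetic acid (used crude, kept below 25 °C)
Conditions: Me3SnOH (4 equiv), 1,2-dichloroethane, 70 °C; cold 0.5 M aq. HCl work-up
Reagents that add atoms: trimethyltin hydroxide, C[Sn](C)(C)O
Why: tin-hydroxide ester hydrolysis transfers hydroxide to the methyl ester under essentially neutral conditions, so C3 is not enolised and the acid is released only on cold acidification.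

**Step 6**
Reactants: 10 2-[(2S)-2-[4-methoxy-3-(3-methylbut-2-en-1-yl)phenyl]-4-oxo-3,4-dihydro-2H-pyran-6-yl]acetic acid
Product: 12 methyl 4-[(2S)-2-[4-methoxy-3-(3-methylbut-2-en-1-yl)phenyl]-4-oxo-3,4-dihydro-2H-pyran-6-yl]-3-oxobutanoate, via acyl imidazolide 11 (not isolated)
Conditions: 1,1'-carbonyldiimidazole (1.1 equiv), THF, 0 °C to rt; then KO2CCH2CO2Me (2 equiv), MgCl2 (2 equiv), Et3N (3 equiv), MeCN–THF, rt; cold dilute aq. HCl work-up
Reagents that add atoms: potassium methyl malonate, COC(=O)CC(=O)[O-].[K+]
Why: decarboxylative Claisen condensation of a magnesium malonate half-ester with an acyl imidazolide should give the β-keto ester (adding C6 and C5) under conditions far too weakly basic to enolise C3.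

**Step 7**
Reactants: 12 methyl 4-[(2S)-2-[4-methoxy-3-(3-methylbut-2-en-1-yl)phenyl]-4-oxo-3,4-dihydro-2H-pyran-6-yl]-3-oxobutanoate
Product: 13 (2S)-5,7-dihydroxy-2-[4-methoxy-3-(3-methylbut-2-en-1-yl)phenyl]-2,3-dihydro-4H-chromen-4-one (4'-O-methyllicoflavanone)
Conditions: DBU (2.5 equiv), THF, 0 °C to rt; AcOH quench, pH 5 buffer work-up
Reagents that add atoms: none
Why: intramolecular Claisen condensation of the polyketide type, in which deprotonation at C8 makes C4a nucleophilic through the dienolate, C4a acylates on the ester (C5) in a six-membered closure, and loss of methanol with enolisation gives the aromatic 5,7-dihydroxy ring; the only other six-membered closure (C6 onto C4) would give a bridged ring and is excluded, and C3 is not deprotonated.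

**Compound list**
1 | (5-formyl-2-methoxyphenyl)boronic acid | COc1ccc(C=O)cc1B(O)O | starting material
2 | 1-bromo-3-methylbut-2-ene (prenyl bromide) | CC(C)=CCBr | starting material
3 | 4-methoxy-3-(3-methylbut-2-en-1-yl)benzaldehyde | COc1ccc(C=O)cc1CC=C(C)C | intermediate
4 | methyl 3,5-dioxohexanoate | COC(=O)CC(=O)CC(C)=O | starting material
5 | methyl 3,5-bis(trimethylsilyloxy)hexa-2,4-dienoate (double-bond isomers) | COC(=O)C=C(O[Si](C)(C)C)C=C(C)O[Si](C)(C)C | intermediate
6 | 1-methoxy-1,3,5-tris(trimethylsilyloxy)hexa-1,3,5-triene (double-bond isomers) | COC(O[Si](C)(C)C)=CC(O[Si](C)(C)C)=CC(=C)O[Si](C)(C)C | intermediate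
7 | (7S)-1-methoxy-7-[4-methoxy-3-(3-methylbut-2-en-1-yl)phenyl]-1,3,7-tris(trimethylsilyloxy)hepta-1,3-dien-5-one (double-bond isomers) | COC(O[Si](C)(C)C)=CC(O[Si](C)(C)C)=CC(=O)C[C@H](O[Si](C)(C)C)c1ccc(OC)c(CC=C(C)C)c1 | intermediate (not isolated)
8 | methyl (7S)-7-hydroxy-7-[4-methoxy-3-(3-methylbut-2-en-1-yl)phenyl]-3,5-dioxoheptanoate | COC(=O)CC(=O)CC(=O)C[C@H](O)c1ccc(OC)c(CC=C(C)C)c1 | intermediate (not isolated)
9 | methyl 2-[(2S)-2-[4-methoxy-3-(3-methylbut-2-en-1-yl)phenyl]-4-oxo-3,4-dihydro-2H-pyran-6-yl]acetate | COc1ccc([C@@H]2CC(=O)C=C(CC(=O)OC)O2)cc1CC=C(C)C | intermediate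
10 | 2-[(2S)-2-[4-methoxy-3-(3-methylbut-2-en-1-yl)phenyl]-4-oxo-3,4-dihydro-2H-pyran-6-yl]acetic acid | COc1ccc([C@@H]2CC(=O)C=C(CC(=O)O)O2)cc1CC=C(C)C | intermediate
11 | 1-{2-[(2S)-2-[4-methoxy-3-(3-methylbut-2-en-1-yl)phenyl]-4-oxo-3,4-dihydro-2H-pyran-6-yl]acetyl}-1H-imidazole | COc1ccc([C@@H]2CC(=O)C=C(CC(=O)n3ccnc3)O2)cc1CC=C(C)C | intermediate (not isolated)
12 | methyl 4-[(2S)-2-[4-methoxy-3-(3-methylbut-2-en-1-yl)phenyl]-4-oxo-3,4-dihydro-2H-pyran-6-yl]-3-oxobutanoate | COc1ccc([C@@H]2CC(=O)C=C(CC(=O)CC(=O)OC)O2)cc1CC=C(C)C | intermediate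
13 | (2S)-5,7-dihydroxy-2-[4-methoxy-3-(3-methylbut-2-en-1-yl)phenyl]-2,3-dihydro-4H-chromen-4-one | COc1ccc([C@@H]2CC(=O)c3c(O)cc(O)cc3O2)cc1CC=C(C)C | target

**Step count**
Total: 7 steps. Longest linear sequence: 6 steps (4 to 13 through steps 2 to 7).

**Steps most likely to fail**

Step 4. The triene may react through an internal carbon, or the donor-substituted aldehyde may be discriminated poorly by the catalyst. The diketo ester may also lactonise or ionise at the benzylic carbinol instead of cyclodehydrating. The fallback sets out from 3 and returns at 9; it sets the stereocentre in a simpler acetate aldol and builds the chain afterwards. Aldehyde 3 and 1-(tert-butylsulfanyl)-1-(trimethylsilyloxy)ethene under Ti(OiPr)4/(S)-BINOL catalysis should give, after mild acidic desilylation, S-tert-butyl (3S)-3-hydroxy-3-[4-methoxy-3-(3-methylbut-2-en-1-yl)phenyl]propanethioate F1. tert-Butyldimethylsilyl chloride and imidazole should convert it into S-tert-butyl (3S)-3-(tert-butyldimethylsilyloxy)-3-[4-methoxy-3-(3-methylbut-2-en-1-yl)phenyl]propanethioate F2. Claisen acylation of the dianion of methyl acetoacetate (NaH, then n-BuLi, THF, −78 °C) by F2 should give methyl (7S)-7-(tert-butyldimethylsilyloxy)-7-[4-methoxy-3-(3-methylbut-2-en-1-yl)phenyl]-3,5-dioxoheptanoate F3. Aqueous trifluoroacetic acid in CH2Cl2 at 0 °C should then remove the silyl group and cyclodehydrate to 9, closing O1–C8a in a separate step.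

Step 7. Ring closure may be slower than base-induced opening of ring C through the C3 enolate (retro-oxa-Michael), which would erode the configuration at C2. The fallback sets out from 10 and returns at 13; it uses a thioester as a much better acyl donor so that a weak amine base suffices. Acid 10 is activated as in step 6 and condensed with the magnesium enolate formed from potassium 3-(ethylsulfanyl)-3-oxopropanoate, MgCl2 and Et3N to give S-ethyl 4-[(2S)-2-[4-methoxy-3-(3-methylbut-2-en-1-yl)phenyl]-4-oxo-3,4-dihydro-2H-pyran-6-yl]-3-oxobutanethioate F4. Et3N in CH2Cl2 at 0 °C should then bring about the Claisen closure and aromatisation to 13.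

Step 6. The vinylogous β-keto acid may lose carbon dioxide, or the acyl imidazolide may eliminate imidazole to a ketene and oligomerise, before C-acylation takes place. The fallback sets out from 10 and returns at 12; it replaces the magnesium malonate by C-acylation of a far more acidic carbon acid followed by neutral thermolysis. Acid 10, 2,2-dimethyl-1,3-dioxane-4,6-dione, dicyclohexylcarbodiimide and 4-(dimethylamino)pyridine in CH2Cl2 at 0 °C should give 5-{2-[(2S)-2-[4-methoxy-3-(3-methylbut-2-en-1-yl)phenyl]-4-oxo-3,4-dihydro-2H-pyran-6-yl]acetyl}-2,2-dimethyl-1,3-dioxane-4,6-dione F5. Heating F5 with methanol in toluene at 70 °C should give 12 by way of the acylketene.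

**Further compounds**
F1 | step 4 | S-tert-butyl (3S)-3-hydroxy-3-[4-methoxy-3-(3-methylbut-2-en-1-yl)phenyl]propanethioate | CC(C)(C)SC(=O)C[C@H](O)c1ccc(OC)c(CC=C(C)C)c1
F2 | step 4 | S-tert-butyl (3S)-3-(tert-butyldimethylsilyloxy)-3-[4-methoxy-3-(3-methylbut-2-en-1-yl)phenyl]propanethioate | CC(C)(C)SC(=O)C[C@H](O[Si](C)(C)C(C)(C)C)c1ccc(OC)c(CC=C(C)C)c1
F3 | step 4 | methyl (7S)-7-(tert-butyldimethylsilyloxy)-7-[4-methoxy-3-(3-methylbut-2-en-1-yl)phenyl]-3,5-dioxoheptanoate | COC(=O)CC(=O)CC(=O)C[C@H](O[Si](C)(C)C(C)(C)C)c1ccc(OC)c(CC=C(C)C)c1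
F4 | step 7 | S-ethyl 4-[(2S)-2-[4-methoxy-3-(3-methylbut-2-en-1-yl)phenyl]-4-oxo-3,4-dihydro-2H-pyran-6-yl]-3-oxobutanethioate | CCSC(=O)CC(=O)CC1=CC(=O)C[C@@H](c2ccc(OC)c(CC=C(C)C)c2)O1
F5 | step 6 | 5-{2-[(2S)-2-[4-methoxy-3-(3-methylbut-2-en-1-yl)phenyl]-4-oxo-3,4-dihydro-2H-pyran-6-yl]acetyl}-2,2-dimethyl-1,3-dioxane-4,6-dione | COc1ccc([C@@H]2CC(=O)C=C(CC(=O)C3C(=O)OC(C)(C)OC3=O)O2)cc1CC=C(C)C
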